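The saturated, acyclic C20 chain is built by desymmetrising dodecanedioic acid 1 with benzyl alcohol 2 to the half ester 3, whose free carboxyl group serves as a traceless radical precursor. Mixed Kolbe electrolysis of 3 with decanoic acid 4 then forges, in one operation, the C11–C12 methylene–methylene bond (C1 = ester carbonyl) of target 5. This bond lies nine methylene groups from the only functional group. Anodic decarboxylation generates an 11-(benzyloxy)-11-oxoundecyl and a nonyl radical, which combine at the platinum anode. The benzyl ester at C1 and its benzene ring, the only ring, are spectators.

Key step: step 2

Remark: the target has no stereocentre and no stereogenic double bond, so it is a single achiral compound and no stereocontrol is needed.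

Step 1
Reactants: 1 dodecanedioic acid; 2 benzyl alcohol
Product: 3 12-(benzyloxy)-12-oxododecanoic acid (monobenzyl dodecanedioate)
Conditions: 1 (2 equiv), 2 (1 equiv), TsOH·H2O (5 mol %), toluene, reflux, Dean–Stark; cool, filter off excess 1; SiO2
Reagents that add atoms: none
Why: Fischer esterification driven by azeotropic removal of water; the two remote carboxyl groups react independently, so an excess of the diacid should channel the benzyl alcohol mainly into the half ester, with unreacted 1 crystallising from cold toluene and the minor dibenzyl diester removed by chromatography.

Step 2
Reactants: 3 12-(benzyloxy)-12-oxododecanoic acid; 4 decanoic acid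
Product: 5 benzyl eicosanoate
Conditions: 3 (1 equiv), 4 (4 equiv), KOH (5 mol % of total CO2H, added after the acids are dissolved), MeOH, 45–50 °C, undivided cell, smooth Pt anode, Pt cathode, constant current ca. 0.25 A cm⁻², ca. 1.3 F per mol CO2H, stopped while still faintly acidic; AcOH; SiO2 (hexane, then hexane/EtOAc)
Reagents that add atoms: none
Why: At the platinum anode both carboxylates are oxidised by one electron and lose CO2, giving the nonyl radical and the 11-(benzyloxy)-11-oxoundecyl radical in high local concentration at the electrode surface, where their cross-combination forms the C11–C12 CH2–CH2 bond; the cathode reduces the carboxyl protons to H2 and regenerates carboxylate, so a catalytic amount of base suffices. The closest known reaction type is the mixed (hetero) Kolbe electrolysis of a fatty acid with an α,ω-diacid half ester, the classical chain-extension route to long-chain esters. No ring is closed and no stereocentre is formed. Cross- versus homo-coupling is statistical, and the excess of cheap 4 should ensure that most radicals from 3 meet a nonyl partner; the by-products octadecane (a hydrocarbon) and dibenzyl docosanedioate (a diester) differ clearly in polarity from monoester 5. Radical coupling over two-electron (Hofer–Moest) oxidation is favoured by the unbranched primary radicals without α-substituents, smooth platinum, high current density and weakly acidic methanol. The benzyl ester, nine methylene groups from the reacting carbon, should be spared because the adsorbed carboxylate layer keeps the arene away from the anode, and because stopping on the acidic side prevents methoxide transesterification.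

Compound list
1 | dodecanedioic acid | OC(=O)CCCCCCCCCCC(=O)O | starting material
2 | benzyl alcohol | OCc1ccccc1 | starting material
3 | 12-(benzyloxy)-12-oxododecanoic acid (monobenzyl dodecanedioate) | OC(=O)CCCCCCCCCCC(=O)OCc1ccccc1 | intermediate
4 | decanoic acid | CCCCCCCCCC(=O)O | starting material
5 | benzyl eicosanoate (eicosanoic acid phenylmethyl ester) | CCCCCCCCCCCCCCCCCCCC(=O)OCc1ccccc1 | target

Total step count: 2
Longest linear sequence: 2 steps (1 → 3 → 5)

Steps most likely to fail (the route has only two steps, so both are ranked):

1. Step 2 (key step). Four processes could erode the yield:
- statistical homo-coupling may lower the share of cross-product;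
- the radicals may be over-oxidised to carbocations, giving methyl ethers and alkenes;
- the waxy products may passivate the anode, or the benzyl group may be oxidised at the anode;
- the benzyl ester may undergo methanolysis if the medium drifts alkaline.

Fallback: a polar alkyl–alkyl cross-coupling that forms the same C11–C12 bond, setting out from benzyl alcohol 2. Esterification of 2 with 11-bromoundecanoic acid F1 (TsOH cat., toluene, Dean–Stark) should give benzyl 11-bromoundecanoate F2. Copper-catalysed Kochi-type coupling of F2 with nonylmagnesium bromide F3 (Li2CuCl4 3 mol %, NMP 4 equiv, THF, 0 °C, slow addition of the Grignard reagent) should then return to the route at target 5. Under these conditions substitution of the primary bromide is expected to outpace addition to the ester.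

2. Step 1. Over-esterification to the dibenzyl diester, or incomplete separation of the half ester from diacid and diester (co-crystallisation, soap emulsions on basic extraction), may make 3 hard to obtain pure.

Fallback: a non-statistical route setting out from benzyl alcohol 2. Esterification of 12-hydroxydodecanoic acid F4 with an excess of 2 (TsOH cat., toluene, Dean–Stark; the excess alcohol suppresses oligoester formation) should give benzyl 12-hydroxydodecanoate F5. Oxidation of its primary alcohol to the acid (TEMPO cat., PhI(OAc)2, MeCN/H2O, rt) should return to the route at half ester 3.

Further compounds
F1 | step 2 | 11-bromoundecanoic acid | OC(=O)CCCCCCCCCCBr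
F2 | step 2 | benzyl 11-bromoundecanoate | BrCCCCCCCCCCC(=O)OCc1ccccc1
F3 | step 2 | nonylmagnesium bromide | CCCCCCCCC[Mg]Br
F4 | step 1 | 12-hydroxydodecanoic acid | OCCCCCCCCCCCC(=O)O
F5 | step 1 | benzyl 12-hydroxydodecanoate | OCCCCCCCCCCCC(=O)OCc1ccccc1
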